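**Retrosynthetic overview**
1. The vanillate ester is cut last (Steglich esterification with O-benzyl vanillic acid); the side-chain CH(CH3) comes from asymmetric hydrogenation of a 2-substituted allylic alcohol.
2. Key disconnection: the C3–side-chain bond and the O–C3a bond of the ether bridge are formed together, by palladium-catalysed syn-carboetherification of a bicyclic hexahydroazulene tertiary alcohol with a 2-bromoallyl silyl ether.
3. Enabling feature: the bridge oxygen on C6 is γ to the fully substituted ring-fusion carbon C3a (O–C6–C5–C4–C3a), C3a is bonded to the side-chain carbon C3, and O and side chain are cis on the cyclopentane; this is the pattern left by syn addition of a transannular C6 alkoxide and a carbon group across a C3=C3a cyclopentene alkene.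
4. The bicyclic alcohol comes from a hexahydroazulene diene: epoxidation of the cycloheptene alkene anti to the angular methyl, acid hydrolysis with inversion at C6, mono-benzylation at C7.
5. Ring order: cyclopentane from diallyl adipate (C8a set by asymmetric decarboxylative allylation); cycloheptene by Negishi coupling and ring-closing metathesis; oxolane and oxane rings (the 8-oxabicyclo[3.2.1]octane) in the key step.

Key step: step 10

Numbering: locants follow azulene numbering of the core (C1–C3 in the five-membered ring, C3a and C8a at the ring fusion, C4–C8 in the seven-membered ring).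
Assumption: the sense of induction of the PHOX ligand in step 2, taken by analogy with the six-membered ketone series, is as stated; if a test showed the opposite sense, the ligand antipode would be used with no other change. In step 12 the enantiomer of the iridium ligand is chosen, by a test, to deliver 20.

**Step 1**
Reactants: 1 diallyl adipate
Product: 3 allyl 1-methyl-2-oxocyclopentane-1-carboxylate (racemic), via sodium β-keto ester enolate 2 (not isolated)
Conditions: NaH (1.05 equiv), toluene, 95 °C; then MeI, DMF, rt (one pot)
Reagents that add atoms: methyl iodide, CI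
Why: Dieckmann condensation gives the stabilised sodium enolate of the β-keto ester, which is C-methylated in the same pot (enolate alkylation); the quaternary carbon is racemic here and is erased in step 2.

**Step 2**
Reactants: 3 allyl 1-methyl-2-oxocyclopentane-1-carboxylate
Product: 4 (R)-2-allyl-2-methylcyclopentan-1-one
Conditions: Pd2(dba)3 (2.5 mol%), (R)-t-BuPHOX [(R)-4-tert-butyl-2-(2-diphenylphosphanylphenyl)-4,5-dihydrooxazole] (6 mol%), THF, 25 °C
Reagents that add atoms: none
Why: Decarboxylative asymmetric allylic alkylation (Tsuji type): zerovalent palladium ionises the allyl ester, loss of CO2 leaves a prochiral enolate paired with the π-allylpalladium cation, and the PHOX ligand decides which enolate face is allylated, setting the quaternary C8a as (R).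

**Step 3**
Reactants: 4 (R)-2-allyl-2-methylcyclopentan-1-one
Product: 6 (R)-5-allyl-5-methylcyclopent-1-en-1-yl trifluoromethanesulfonate, via potassium enolate 5 (not isolated)
Conditions: KN(SiMe3)2, THF, −78 °C; then PhNTf2, −78 °C to 0 °C
Reagents that add atoms: N-phenyl-bis(trifluoromethanesulfonimide), O=S(=O)(N(c1ccccc1)S(=O)(=O)C(F)(F)F)C(F)(F)F
Why: Enol triflate formation: only one α-carbon carries hydrogens, so a single enolate forms and is O-sulfonylated; no stereocentre is touched.

**Step 4**
Reactants: 6 (R)-5-allyl-5-methylcyclopent-1-en-1-yl trifluoromethanesulfonate; 7 4-bromo-2-methylbut-1-ene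
Product: 9 (R)-5-allyl-5-methyl-1-(3-methylbut-3-en-1-yl)cyclopent-1-ene, via alkylzinc bromide 8 (not isolated)
Conditions: 7, Zn dust, LiCl, THF, 40 °C; then 6, Pd(dppf)Cl2 (5 mol%), THF, 50 °C
Reagents that add atoms: none
Why: Negishi coupling: zinc insertion gives the homoallylic alkylzinc bromide, which couples with the alkenyl triflate, the wide-bite-angle dppf ligand favouring reductive elimination over β-hydride elimination.

**Step 5**
Reactants: 9 (R)-5-allyl-5-methyl-1-(3-methylbut-3-en-1-yl)cyclopent-1-ene
Product: 10 (8aR)-6,8a-dimethyl-1,2,4,5,8,8a-hexahydroazulene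
Conditions: second-generation Grubbs catalyst RuCl2(H2IMes)(PCy3)(=CHPh) (5 mol%), CH2Cl2 (dilute), 40 °C
Reagents that add atoms: none
Why: Ring-closing metathesis between the allyl alkene and the 1,1-disubstituted alkene closes the seven-membered ring as a trisubstituted cycloheptene, while the hindered trisubstituted cyclopentene alkene should stay out of the metathesis.

**Step 6**
Reactants: 10 (8aR)-6,8a-dimethyl-1,2,4,5,8,8a-hexahydroazulene
Product: 11 (6R,7S,8aR)-6,7-epoxy-6,8a-dimethyl-1,2,4,5,6,7,8,8a-octahydroazulene (epoxide oxygen anti to the C8a methyl)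
Conditions: mCPBA (1.0 equiv), NaHCO3, CH2Cl2, −20 °C
Reagents that add atoms: 3-chloroperoxybenzoic acid, O=C(OO)c1cccc(Cl)c1
Why: Prilezhaev epoxidation: the cycloheptene alkene is the more accessible of the two trisubstituted alkenes (the cyclopentene alkene is flanked on both faces by the substituents of the quaternary C8a), and the peracid should approach anti to the pseudoaxial angular methyl, which sets C6 and C7.

**Step 7**
Reactants: 11 (6R,7S,8aR)-6,7-epoxy-6,8a-dimethyl-1,2,4,5,6,7,8,8a-octahydroazulene
Product: 12 (6S,7S,8aR)-6,8a-dimethyl-1,2,4,5,6,7,8,8a-octahydroazulene-6,7-diol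
Conditions: HClO4 (cat.), THF/H2O, 0 °C, short reaction time
Reagents that add atoms: water, O
Why: Acid-catalysed epoxide hydrolysis: water opens the protonated trisubstituted epoxide at the tertiary C6 with inversion (borderline SN2), which puts the C6 hydroxyl on the face of the C8a methyl and leaves the C7 oxygen in place, giving the trans-diol.

**Step 8**
Reactants: 12 (6S,7S,8aR)-6,8a-dimethyl-1,2,4,5,6,7,8,8a-octahydroazulene-6,7-diol
Product: 14 (6S,7S,8aR)-7-(benzyloxy)-6,8a-dimethyl-1,2,4,5,6,7,8,8a-octahydroazulen-6-ol, via sodium C7-alkoxide 13 (not isolated)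
Conditions: NaH (1.05 equiv), THF/DMF, 0 °C; then BnBr, Bu4NI (cat.), 0 °C to rt
Reagents that add atoms: benzyl bromide, BrCc1ccccc1
Why: Williamson ether synthesis: the secondary alkoxide is far more nucleophilic than the hindered tertiary one, so one equivalent of base and benzyl bromide should give the C7 benzyl ether selectively.

**Step 9**
Reactants: 15 2-bromoprop-2-en-1-ol
Product: 16 [(2-bromoprop-2-en-1-yl)oxy](tert-butyl)dimethylsilane
Conditions: TBSCl, imidazole, CH2Cl2, 0 °C to rt
Reagents that add atoms: tert-butyldimethylsilyl chloride, CC(C)(C)[Si](C)(C)Cl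
Why: Standard silylation of a primary allylic alcohol, which masks the hydroxyl against the alkoxide base of step 10.

**Step 10**
Reactants: 14 (6S,7S,8aR)-7-(benzyloxy)-6,8a-dimethyl-1,2,4,5,6,7,8,8a-octahydroazulen-6-ol; 16 [(2-bromoprop-2-en-1-yl)oxy](tert-butyl)dimethylsilane
Product: 18 tert-butyl({2-[(3R,3aS,6S,7S,8aR)-7-(benzyloxy)-6,8a-dimethyloctahydro-1H-3a,6-epoxyazulen-3-yl]prop-2-en-1-yl}oxy)dimethylsilane, via sodium C6-alkoxide 17 (not isolated)
Conditions: Pd2(dba)3 (2.5 mol%), DPEphos (6 mol%), NaOtBu (2 equiv), 16 (2 equiv), toluene, 100 °C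
Reagents that add atoms: none
Why: Proposed new method: oxidative addition of zerovalent palladium into the alkenyl C–Br bond of 16 and bromide/alkoxide exchange with 17 should give an alkenylpalladium tertiary alkoxide, whose C3=C3a alkene inserts suprafacially (syn) into the Pd–O bond across the seven-membered ring, after which C(sp3)–C(sp2) reductive elimination with retention forms the C3–side-chain bond; the closest known reaction type is the palladium-catalysed carboetherification of γ-hydroxy alkenes with aryl and alkenyl bromides, established for tertiary alcohols, 1,1-disubstituted alkenes and cyclic disubstituted alkenes but not for transannular attack on a trisubstituted ring alkene. The oxolane ring (O, C6, C5, C4, C3a) closes in the 5-exo-trig mode and, because C6 and C3a are 1,4-related in the cycloheptene, the same C–O bond closes the oxane ring (6-exo) and with it the whole 8-oxabicyclo[3.2.1]octane. The configuration at C3a is dictated by the tether: the C6 oxygen can reach C3a only on the ring face it already occupies, which is the face of the C8a methyl. The configuration at C3 follows from the syn insertion and the retentive reductive elimination, which place the alkenyl group cis to the new C–O bond. The step needs reductive elimination to outrun β-hydride elimination of the secondary alkylpalladium intermediate, which the wide-bite-angle DPEphos ligand and the absence of hydrogen on C3a should help, and it needs the C7 oxygen to stay out, which the benzyl ether secures.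

**Step 11**
Reactants: 18 the tricyclic silyl ether
Product: 19 2-[(3R,3aS,6S,7S,8aR)-7-(benzyloxy)-6,8a-dimethyloctahydro-1H-3a,6-epoxyazulen-3-yl]prop-2-en-1-ol
Conditions: Bu4NF, THF, 0 °C to rt
Reagents that add atoms: none
Why: Fluoride-mediated desilylation of the primary silyl ether; the benzyl ether and the bridging ether are inert.

**Step 12**
Reactants: 19 the allylic alcohol
Product: 20 (2S)-2-[(3R,3aS,6S,7S,8aR)-7-(benzyloxy)-6,8a-dimethyloctahydro-1H-3a,6-epoxyazulen-3-yl]propan-1-ol
Conditions: H2 (5 bar), [Ir(cod)(tBu-PHOX)][B(C6H3-3,5-(CF3)2)4] (2 mol%; the ligand enantiomer that gives the (2S)-alcohol), CH2Cl2, rt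
Reagents that add atoms: none
Why: Iridium-catalysed asymmetric hydrogenation of a 2-substituted (1,1-disubstituted) allylic alcohol: the cationic iridium phosphine–oxazoline catalyst selects the alkene face and so sets the side-chain centre as (S), and the substrate's own bias (C3–H eclipsing the C–CH2OH bond to avoid 1,2-allylic strain, hydrogen delivered anti to the bulky C3a) is predicted to point the same way.

**Step 13**
Reactants: 20 the saturated primary alcohol; 21 4-(benzyloxy)-3-methoxybenzoic acid
Product: 22 (2S)-2-[(3R,3aS,6S,7S,8aR)-7-(benzyloxy)-6,8a-dimethyloctahydro-1H-3a,6-epoxyazulen-3-yl]propyl 4-(benzyloxy)-3-methoxybenzoate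
Conditions: DCC, DMAP (cat.), CH2Cl2, 0 °C to rt
Reagents that add atoms: none
Why: Steglich esterification of the unhindered primary alcohol; the phenol is masked as its benzyl ether so that it cannot be acylated.

**Step 14**
Reactants: 22 the dibenzyl-protected ester
Product: 23 (2S)-2-[(3R,3aS,6S,7S,8aR)-7-hydroxy-6,8a-dimethyloctahydro-1H-3a,6-epoxyazulen-3-yl]propyl 4-hydroxy-3-methoxybenzoate (target, CNP0277205.1)
Conditions: H2 (1 atm), Pd(OH)2/C, EtOAc/EtOH, rt
Reagents that add atoms: none
Why: Hydrogenolysis of the aryl benzyl ether and of the secondary alkyl benzyl ether; the benzoate ester, the bridging ether and all stereocentres are not affected.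

**Compound list**
1 | diallyl adipate | C=CCOC(=O)CCCCC(=O)OCC=C | starting material
2 | sodium enolate of allyl 2-oxocyclopentane-1-carboxylate | C=CCOC(=O)C1=C([O-])CCC1.[Na+] | intermediate
3 | allyl 1-methyl-2-oxocyclopentane-1-carboxylate (racemic) | C=CCOC(=O)C1(C)CCCC1=O | intermediate
4 | (R)-2-allyl-2-methylcyclopentan-1-one | C=CC[C@@]1(C)CCCC1=O | intermediate
5 | potassium (R)-5-allyl-5-methylcyclopent-1-en-1-olate | C=CC[C@@]1(C)CCC=C1[O-].[K+] | intermediate
6 | (R)-5-allyl-5-methylcyclopent-1-en-1-yl trifluoromethanesulfonate | C=CC[C@@]1(C)CCC=C1OS(=O)(=O)C(F)(F)F | intermediate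
7 | 4-bromo-2-methylbut-1-ene | C=C(C)CCBr | starting material
8 | (3-methylbut-3-en-1-yl)zinc bromide | C=C(C)CC[Zn]Br | intermediate
9 | (R)-5-allyl-5-methyl-1-(3-methylbut-3-en-1-yl)cyclopent-1-ene | C=CC[C@@]1(C)CCC=C1CCC(C)=C | intermediate
10 | (8aR)-6,8a-dimethyl-1,2,4,5,8,8a-hexahydroazulene | C[C@]12CCC=C1CCC(C)=CC2 | intermediate
11 | (6R,7S,8aR)-6,7-epoxy-6,8a-dimethyl-1,2,4,5,6,7,8,8a-octahydroazulene | C[C@]12CCC=C1CC[C@@]3(C)O[C@H]3C2 | intermediate
12 | (6S,7S,8aR)-6,8a-dimethyl-1,2,4,5,6,7,8,8a-octahydroazulene-6,7-diol | C[C@]12CCC=C1CC[C@](C)(O)[C@@H](O)C2 | intermediate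
13 | sodium C7-alkoxide of diol 12 | C[C@]12CCC=C1CC[C@](C)(O)[C@@H]([O-])C2.[Na+] | intermediate
14 | (6S,7S,8aR)-7-(benzyloxy)-6,8a-dimethyl-1,2,4,5,6,7,8,8a-octahydroazulen-6-ol | C[C@]12CCC=C1CC[C@](C)(O)[C@@H](OCc3ccccc3)C2 | intermediate
15 | 2-bromoprop-2-en-1-ol | C=C(Br)CO | starting material
16 | [(2-bromoprop-2-en-1-yl)oxy](tert-butyl)dimethylsilane | C=C(Br)CO[Si](C)(C)C(C)(C)C | intermediate
17 | sodium C6-alkoxide of alcohol 14 | C[C@]12CCC=C1CC[C@](C)([O-])[C@@H](OCc3ccccc3)C2.[Na+] | intermediate
18 | tert-butyl({2-[(3R,3aS,6S,7S,8aR)-7-(benzyloxy)-6,8a-dimethyloctahydro-1H-3a,6-epoxyazulen-3-yl]prop-2-en-1-yl}oxy)dimethylsilane | C=C(CO[Si](C)(C)C(C)(C)C)[C@H]2CC[C@]3(C)C[C@H](OCc5ccccc5)[C@]4(C)CC[C@]23O4 | intermediate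
19 | 2-[(3R,3aS,6S,7S,8aR)-7-(benzyloxy)-6,8a-dimethyloctahydro-1H-3a,6-epoxyazulen-3-yl]prop-2-en-1-ol | C=C(CO)[C@H]2CC[C@]3(C)C[C@H](OCc5ccccc5)[C@]4(C)CC[C@]23O4 | intermediate
20 | (2S)-2-[(3R,3aS,6S,7S,8aR)-7-(benzyloxy)-6,8a-dimethyloctahydro-1H-3a,6-epoxyazulen-3-yl]propan-1-ol | OC[C@@H](C)[C@H]2CC[C@]3(C)C[C@H](OCc5ccccc5)[C@]4(C)CC[C@]23O4 | intermediate
21 | 4-(benzyloxy)-3-methoxybenzoic acid | COc1cc(C(=O)O)ccc1OCc1ccccc1 | starting material
22 | (2S)-2-[(3R,3aS,6S,7S,8aR)-7-(benzyloxy)-6,8a-dimethyloctahydro-1H-3a,6-epoxyazulen-3-yl]propyl 4-(benzyloxy)-3-methoxybenzoate | COc1cc(C(=O)OC[C@@H](C)[C@H]2CC[C@]3(C)C[C@H](OCc5ccccc5)[C@]4(C)CC[C@]23O4)ccc1OCc1ccccc1 | intermediate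
23 | (2S)-2-[(3R,3aS,6S,7S,8aR)-7-hydroxy-6,8a-dimethyloctahydro-1H-3a,6-epoxyazulen-3-yl]propyl 4-hydroxy-3-methoxybenzoate | COc1cc(C(=O)OC[C@@H](C)[C@H]2CC[C@]3(C)C[C@H](O)[C@]4(C)CC[C@]23O4)ccc1O | target

**Step count**
Total: 14 steps. Longest linear sequence: 13 steps (steps 1 to 8 and 10 to 14); step 9 prepares the second fragment.

**Steps most likely to fail**

1. Step 10 (key step, proposed new method). What may go wrong: the transannular insertion of the hindered trisubstituted alkene into the Pd–O bond may be too slow, or β-hydride elimination of the secondary alkylpalladium intermediate may outrun reductive elimination, giving an allylic ether without the side chain. The fallback uses known chemistry, sets out from 14 and comes back at 18. Transannular iodoetherification of 14 (N-iodosuccinimide, MeCN, 0 °C; Markovnikov, anti addition) should give the iodo ether (3R,3aR,6S,7S,8aR)-7-(benzyloxy)-3-iodo-6,8a-dimethyloctahydro-1H-3a,6-epoxyazulene F1, with the bridge already closed on the face of the C8a methyl. Nickel-catalysed reductive cross-electrophile coupling of F1 with 16 (NiBr2(dme), 4,4'-di-tert-butyl-2,2'-bipyridine, Zn, DMA, rt) would then form the C3–side-chain bond and return to 18. In this variant C3 is set when the C3 radical is captured by nickel, expected on the face of the ring oxygen because the other face carries the axial C4 methylene; a C3 epimer would have to be separated, and β-oxygen elimination of the organonickel is the process to watch.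

2. Step 6. What may go wrong: poor facial selectivity of the peracid (attack syn to the angular methyl) or competing epoxidation of the cyclopentene alkene. The fallback sets out from 10 and comes back at 12, bypassing 11. A reagent-controlled Shi epoxidation (D-fructose-derived ketone, KHSO5 as Oxone 2KHSO5·KHSO4·K2SO4, K2CO3, MeCN/dimethoxymethane/H2O, 0 °C) is aimed at the opposite face, syn to the C8a methyl, as the spiro transition-state model predicts for this ketone; the bulky dioxirane should also discriminate better against the neopentylic cyclopentene alkene. It would give the epoxide (6S,7R,8aR)-6,7-epoxy-6,8a-dimethyl-1,2,4,5,6,7,8,8a-octahydroazulene F2. Opening of F2 by hydroxide at the less substituted C7 with inversion (KOH, DMSO/H2O, 100 °C) gives the same trans-diol 12, because inversion at C7 of this epoxide and inversion at C6 of epoxide 11 converge.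

3. Step 12. What may go wrong: catalyst–substrate mismatch or isomerisation of the allylic alcohol to an aldehyde, leading to poor control of the side-chain centre. The fallback sets out from 14 and comes back at 20. The coupling of step 10 is run with 2-bromopropene in place of 16 to give (3R,3aS,6S,7S,8aR)-7-(benzyloxy)-6,8a-dimethyl-3-(prop-1-en-2-yl)octahydro-1H-3a,6-epoxyazulene F3. Hydroboration–oxidation of F3 (9-BBN, THF, rt; then NaOH, H2O2) gives 20. Here the terminal CH2 becomes CH2OH instead of CH3, so the same facial preference of the alkene leads to the opposite configuration at the new centre; the sequence is therefore the stereochemical complement of a hydrogenation that adds to the wrong face.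

**Further compounds**
F1 | step 10 | (3R,3aR,6S,7S,8aR)-7-(benzyloxy)-3-iodo-6,8a-dimethyloctahydro-1H-3a,6-epoxyazulene | I[C@@H]2CC[C@]3(C)C[C@H](OCc5ccccc5)[C@]4(C)CC[C@]23O4
F2 | step 6 | (6S,7R,8aR)-6,7-epoxy-6,8a-dimethyl-1,2,4,5,6,7,8,8a-octahydroazulene | C[C@]12CCC=C1CC[C@]3(C)O[C@@H]3C2
F3 | step 12 | (3R,3aS,6S,7S,8aR)-7-(benzyloxy)-6,8a-dimethyl-3-(prop-1-en-2-yl)octahydro-1H-3a,6-epoxyazulene | C=C(C)[C@H]2CC[C@]3(C)C[C@H](OCc5ccccc5)[C@]4(C)CC[C@]23O4
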